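**Assumption:** the target SMILES has no stereocentre and no stereogenic double bond, so the compound is achiral and there is no enantiomer to select; the route makes this one achiral compound.

## Retrosynthetic overview

1. The benzene ring and the whole aryl–C3 skeleton come intact from eugenol (1); no ring is formed anywhere in the route.
2. Primary C–O bond: 4-(3-hydroxypropyl)-2-methoxyphenol (3) from 1 by anti-Markovnikov hydroboration–oxidation (borane 2 in the flask).
3. Aryl C–O bond next to the phenol (key bond, proposed new step): catechol 6 from 3 by O-boryl-directed C–H borylation with [Ir(OMe)(cod)]2/dtbpy (4 and 5 in the flask), then oxidation.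
4. Ester C–O bond, made last: target 8 from 6 and vinyl stearate (7) by lipase acylation of the primary alcohol only.

## Route

Step 1
Reactants: 1 eugenol (4-allyl-2-methoxyphenol)
Product: 3 4-(3-hydroxypropyl)-2-methoxyphenol (dihydroconiferyl alcohol), via bis(9-BBN) adduct 2 (not isolated)
Conditions: 9-BBN dimer (2.2 equiv B–H), THF, 0 °C to rt; then 3 M NaOH, 30% H2O2, 0 °C to rt
Reagents that add atoms: hydrogen peroxide, OO
Why: Hydroboration–oxidation: the bulky 9-BBN puts boron on the terminal alkene carbon (anti-Markovnikov), the phenol is masked in the flask as its borinate, and alkaline H2O2 replaces C–B by C–OH; no stereocentre is formed.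

Step 2
Reactants: 3 4-(3-hydroxypropyl)-2-methoxyphenol
Product: 6 3-(3,4-dihydroxy-5-methoxyphenyl)propan-1-ol, via bis(O-Bpin) ether 4 (not isolated), via ring-borylated tris(Bpin) species 5 (not isolated)
Conditions: HBpin (3.6 equiv), [Ir(OMe)(cod)]2 (2 mol%), dtbpy (4 mol%), THF, 25 then 80 °C (sealed); then 30% H2O2, aq NaHCO3, 0 °C to rt, argon; Na2S2O3 then 1 M HCl work-up
Reagents that add atoms: hydrogen peroxide, OO
Why: Proposed new method: HBpin first turns both OH groups into O–Bpin groups (loss of H2), then (dtbpy)Ir(Bpin)3, a trivalent iridium tris(boryl) complex, cleaves the one C–H bond that flanks the aryloxyboronate (C6 of the phenol), because C3–H is shut in between OMe and the side chain, C5–H sits beside the alkyl chain without any assistance, the electron-rich O–Bpin oxygen attracts the electron-poor bipyridine ligand in the C–H cleavage transition state, and an O(Me)→B contact is expected to hold the boryl group on the methoxy side away from C6–H; H2O2 then converts C–B into C–OH and the O–B esters are hydrolysed on work-up, so oxygen can enter only at a C–H carbon and neither demethylation nor quinone methide formation (the usual fate of guaiacols under direct two-electron phenol oxidants) is possible; closest known reaction type: ortho C–H borylation of simple phenols through aryloxyboronates formed in the flask with [Ir(OMe)(cod)]2/bipyridine catalysts, combined with arylboronate oxidation, which to the best of present knowledge has not been shown on a 2-methoxy-4-alkylphenol (guaiacyl unit) carrying a free alcohol nor used as a one-flask phenol-to-catechol hydroxylation; no stereocentre is formed.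

Step 3
Reactants: 6 3-(3,4-dihydroxy-5-methoxyphenyl)propan-1-ol; 7 vinyl stearate (ethenyl octadecanoate)
Product: 8 3-(3,4-dihydroxy-5-methoxyphenyl)propyl octadecanoate (target)
Conditions: Novozym 435 (immobilised Candida antarctica lipase B), 7 (1.5 equiv), 2-methyl-2-butanol, 45 °C
Reagents that add atoms: none
Why: Lipase-catalysed irreversible transesterification: the serine acyl-enzyme passes the stearoyl group only to the unhindered primary aliphatic OH (phenolic OH groups are not acylated by this enzyme) and the vinyl alcohol set free tautomerises to acetaldehyde, which drives the reaction; no stereocentre is formed.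

## Compound list

1 | eugenol (4-allyl-2-methoxyphenol) | C=CCc1ccc(O)c(OC)c1 | starting material
2 | 9-[3-(4-{(9-borabicyclo[3.3.1]nonan-9-yl)oxy}-3-methoxyphenyl)propyl]-9-borabicyclo[3.3.1]nonane (O,C-bis(9-BBN) adduct of eugenol) | COc1cc(CCCB2C3CCCC2CCC3)ccc1OB1C2CCCC1CCC2 | intermediate
3 | 4-(3-hydroxypropyl)-2-methoxyphenol (dihydroconiferyl alcohol) | COc1cc(CCCO)ccc1O | intermediate
4 | 2-{2-methoxy-4-[3-((4,4,5,5-tetramethyl-1,3,2-dioxaborolan-2-yl)oxy)propyl]phenoxy}-4,4,5,5-tetramethyl-1,3,2-dioxaborolane (both OH groups of 3 as O–Bpin) | COc1cc(CCCOB2OC(C)(C)C(C)(C)O2)ccc1OB1OC(C)(C)C(C)(C)O1 | intermediate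
5 | 2-{2-methoxy-6-(4,4,5,5-tetramethyl-1,3,2-dioxaborolan-2-yl)-4-[3-((4,4,5,5-tetramethyl-1,3,2-dioxaborolan-2-yl)oxy)propyl]phenoxy}-4,4,5,5-tetramethyl-1,3,2-dioxaborolane (4 with a C–Bpin group on the ring carbon next to the aryloxyboronate) | COc1cc(CCCOB2OC(C)(C)C(C)(C)O2)cc(B2OC(C)(C)C(C)(C)O2)c1OB1OC(C)(C)C(C)(C)O1 | intermediate
6 | 3-(3,4-dihydroxy-5-methoxyphenyl)propan-1-ol | COc1cc(CCCO)cc(O)c1O | intermediate
7 | vinyl stearate (ethenyl octadecanoate) | CCCCCCCCCCCCCCCCCC(=O)OC=C | starting material
8 | 3-(3,4-dihydroxy-5-methoxyphenyl)propyl octadecanoate | CCCCCCCCCCCCCCCCCC(=O)OCCCc1cc(O)c(O)c(OC)c1 | target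

## Step count and risk

Total step count: 3. Longest linear sequence: 3 steps (1 → 3 → 6 → 8).

Steps most likely to fail, in order of risk:

**Step 2 (proposed new C–H hydroxylation).** Risks are slow borylation beside the crowded aryloxyboronate, some borylation at C5, or over-oxidation of the electron-rich catechol. The fallback uses known chemistry and sets out from 3. Ortho-formylation with MgCl2, Et3N and paraformaldehyde in MeCN at reflux puts a formyl group on the only free position ortho to the phenol and gives 2-hydroxy-5-(3-hydroxypropyl)-3-methoxybenzaldehyde F2. Dakin oxidation of this salicylaldehyde (30% H2O2, aq NaOH, 0 °C to rt under nitrogen, then HCl) gives the catechol and comes back to the route at 6. This is the classical o-vanillin to 3-methoxycatechol conversion on a substituted substrate.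

**Step 3 (lipase acylation).** Risks are poor solubility of the polar triol, slow conversion, or enzyme inhibition by acetaldehyde. The fallback sets out from 6. Exhaustive acylation with stearoyl chloride (3.3 equiv, pyridine, cat. DMAP, CH2Cl2, 0 °C to rt) gives 3-[3,4-bis(octadecanoyloxy)-5-methoxyphenyl]propyl octadecanoate F3. Pyrrolidine (2.2 equiv, THF, 0 °C to rt, argon) then cleaves the two aryl esters by aminolysis, which is far faster than aminolysis of the alkyl ester, and comes back to the route at 8.

**Step 1 (hydroboration–oxidation).** Risks are incomplete hydroboration because the free phenol consumes borane, and oxidation of the phenol in alkaline peroxide. The fallback sets out from 1. Anti-Markovnikov hydrosilylation with HSi(OEt)3 and Pt2[(CH2=CHSiMe2)2O]3 (0.05 mol% Pt) in toluene at 60 °C gives 2-methoxy-4-[3-(triethoxysilyl)propyl]phenol F1. Tamao oxidation (KF, KHCO3, 30% H2O2, THF/MeOH, 50 °C) turns the C–Si bond into C–OH and comes back to the route at 3.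

Further compounds
F1 | step 1 | 2-methoxy-4-[3-(triethoxysilyl)propyl]phenol | CCO[Si](CCCc1ccc(O)c(OC)c1)(OCC)OCC
F2 | step 2 | 2-hydroxy-5-(3-hydroxypropyl)-3-methoxybenzaldehyde | O=Cc1cc(CCCO)cc(OC)c1O
F3 | step 3 | 3-[3,4-bis(octadecanoyloxy)-5-methoxyphenyl]propyl octadecanoate | CCCCCCCCCCCCCCCCCC(=O)OCCCc1cc(OC)c(OC(=O)CCCCCCCCCCCCCCCCC)c(OC(=O)CCCCCCCCCCCCCCCCC)c1
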